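## Retrosynthetic overview

- Target 15 comes from its bis(silyl) ether 14 by fluoride desilylation.
- Ring B of 14 is disconnected at C4'–C5' and C5'–C6'. C5' with its three-carbon chain sits para to the C2' oxygen, between unsubstituted C4' and C6', with oxygens on C1', C2' and C3'. That is the pattern of 3-aryloxy-5-methoxy-4-pyranone 7 with its ring oxygen replaced by the ylide carbon of phosphonium salt 9.
- Pyranone 7 comes from ketone 4 and two one-carbon units from amide acetal 5. Ketone 4 comes from phenol 1 and epoxide 2 by way of alcohol 3, so the crowded aryl–O bond to ring B is made as an alkyl aryl ether by SN2 before ring B exists.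
- Salt 9 comes from bromide 8 and triphenylphosphine.
- Ring order: ring A is bought, the pyranone ring is formed in step 3, and ring B is formed from it in step 5.

Key step: step 5

Remark on the chemistry: the target has no stereocentre, so racemic glycidyl methyl ether is used; the carbinol centre of 3 is removed by the oxidation in step 2.

## Route

Step 1
Reactants: 1 2,6-dimethoxy-4-propylphenol; 2 glycidyl methyl ether (racemic)
Product: 3 rac-1-(2,6-dimethoxy-4-propylphenoxy)-3-methoxypropan-2-ol
Conditions: 2 (1.5 equiv), K2CO3 (0.2 equiv), DMF, 90 °C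
Reagents that add atoms: none
Why: Base-catalysed SN2 opening of the epoxide by the phenoxide at the unhindered terminal carbon (phenol–glycidyl ether addition) should give the secondary alcohol, whose carbinol centre forms racemic and is destroyed in step 2.

Step 2
Reactants: 3 rac-1-(2,6-dimethoxy-4-propylphenoxy)-3-methoxypropan-2-ol
Product: 4 1-(2,6-dimethoxy-4-propylphenoxy)-3-methoxypropan-2-one
Conditions: Dess–Martin periodinane (1.3 equiv), CH2Cl2, 0 °C to rt
Reagents that add atoms: none
Why: Dess–Martin oxidation of a secondary alcohol runs under near-neutral conditions that should leave the electron-rich aryl ether untouched.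

Step 3
Reactants: 4 1-(2,6-dimethoxy-4-propylphenoxy)-3-methoxypropan-2-one; 5 N,N-dimethylformamide dimethyl acetal
Product: 7 3-(2,6-dimethoxy-4-propylphenoxy)-5-methoxy-4H-pyran-4-one, via bis(enaminone) 6 (not isolated)
Conditions: 5 (neat, excess), 110 °C, MeOH distilled off; concentrate; then 2 M aq HCl, THF, 50 °C
Reagents that add atoms: water, O
Why: Double aminomethylenation of the two oxygen-activated α-methylene groups by the amide acetal, then acid hydrolysis of one vinylogous amide and addition–elimination of the resulting enol oxygen on the other with loss of dimethylamine, is the established way from a ketone with two α-CH2 groups to a 3,5-disubstituted 4-pyranone.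

Step 4
Reactants: 8 (4-bromobutoxy)(tert-butyl)dimethylsilane
Product: 9 [4-(tert-butyldimethylsilyloxy)butyl]triphenylphosphonium bromide
Conditions: PPh3 (1.1 equiv), MeCN, reflux
Reagents that add atoms: triphenylphosphine, c1ccc(cc1)P(c1ccccc1)c1ccccc1
Why: SN2 quaternisation of triphenylphosphine by a primary bromide should proceed cleanly, and the silyl ether is inert to these neutral conditions.

Step 5
Reactants: 7 3-(2,6-dimethoxy-4-propylphenoxy)-5-methoxy-4H-pyran-4-one; 9 [4-(tert-butyldimethylsilyloxy)butyl]triphenylphosphonium bromide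
Product: 14 tert-butyl{3-[4-(tert-butyldimethylsilyloxy)-3-(2,6-dimethoxy-4-propylphenoxy)-5-methoxyphenyl]propoxy}dimethylsilane, via phosphorane 10 (not isolated), via silyloxypyrylium triflate 11 (not isolated), via 2H-pyran adduct 12 (not isolated), via dienal phosphonium salt 13 (not isolated)
Conditions: 9 (1.2 equiv), NaN(SiMe3)2 (1.2 equiv), THF, −78 to 0 °C; separately 7, TBSOTf (1.05 equiv), CH2Cl2, 0 °C to rt; ylide solution added to the pyrylium solution at −78 °C; then NaN(SiMe3)2 (1.3 equiv), −78 °C to rt, then 50 °C
Reagents that add atoms: tert-butyldimethylsilyl trifluoromethanesulfonate (TBSOTf), CC(C)(C)[Si](C)(C)OS(=O)(=O)C(F)(F)F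
Why: Proposed new method: TBSOTf should silylate the carbonyl oxygen of 7 to the 4-silyloxypyrylium triflate 11, the carbon of phosphorane 10 should add to one of its unsubstituted α-carbons to give 2H-pyran 12, and 12 should open by oxa-6π electrocyclic ring opening to dienal 13, whose allylic phosphonium centre is turned into an ylide by the second portion of NaN(SiMe3)2. Ring B then closes by 6-exo-trig addition of this ylide carbon to the formyl carbon (equally a 6π closure of the delocalised phosphonium trienolate), and the oxaphosphetane loses Ph3PO, which carries off the former ring oxygen, so that the ylide carbon becomes C5' bonded to C4' and C6' and the silylated pyranone oxygen becomes the C2' silyl ether. The closest known reactions are the conversion of 2,4,6-trisubstituted pyrylium salts into benzenes by alkylidenetriphenylphosphoranes and of 4-pyranones into 4-nitrophenols by nitromethane and base, together with the known C2 addition of carbon nucleophiles to 4-silyloxypyrylium ions from 4-pyranones; the combination on a 3,5-dioxygenated silyloxypyrylium ion with a non-stabilised ylide is untested. No stereocentre remains in the product, and the geometry of the alkene next to the phosphonium carbon should not matter, because the delocalised ylide and the reversible 2H-pyran–dienal equilibrium allow the cisoid arrangement to be reached before the irreversible, aromatising loss of Ph3PO. The step needs attack at an α-carbon and not at C4 or at silicon, which the free, most electron-poor α-CH positions next to the oxonium oxygen, the flanked C4 and the bulky tert-butyl group on silicon should secure, while the choice between the two α-carbons is immaterial since both lead to the same arene. Only a slight excess of TBSOTf and inverse addition at −78 °C are used so that silylation of the ylide, proton transfer from 12 to unreacted ylide and intermolecular olefination of 13 are kept down.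

Step 6
Reactants: 14 tert-butyl{3-[4-(tert-butyldimethylsilyloxy)-3-(2,6-dimethoxy-4-propylphenoxy)-5-methoxyphenyl]propoxy}dimethylsilane
Product: 15 2-(2,6-dimethoxy-4-propylphenoxy)-4-(3-hydroxypropyl)-6-methoxyphenol
Conditions: TBAF (3 equiv), AcOH (3 equiv), THF, 0 °C to rt
Reagents that add atoms: none
Why: Fluoride-mediated desilylation should cleave both the aryl and the primary alkyl silyl ether, and the acetic acid buffer keeps the electron-rich phenol from standing as an easily oxidised phenoxide.

## Compound list

1 | 2,6-dimethoxy-4-propylphenol | CCCc1cc(OC)c(O)c(OC)c1 | starting material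
2 | glycidyl methyl ether, 2-(methoxymethyl)oxirane, racemic | COCC1CO1 | starting material
3 | rac-1-(2,6-dimethoxy-4-propylphenoxy)-3-methoxypropan-2-ol | CCCc1cc(OC)c(OCC(O)COC)c(OC)c1 | intermediate
4 | 1-(2,6-dimethoxy-4-propylphenoxy)-3-methoxypropan-2-one | CCCc1cc(OC)c(OCC(=O)COC)c(OC)c1 | intermediate
5 | N,N-dimethylformamide dimethyl acetal | COC(OC)N(C)C | starting material
6 | 1,5-bis(dimethylamino)-2-(2,6-dimethoxy-4-propylphenoxy)-4-methoxypenta-1,4-dien-3-one (alkene geometry not assigned; formed in the flask, not isolated) | CN(C)C=C(OC)C(=O)C(=CN(C)C)Oc1c(OC)cc(CCC)cc1OC | intermediate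
7 | 3-(2,6-dimethoxy-4-propylphenoxy)-5-methoxy-4H-pyran-4-one | COC1=COC=C(Oc2c(OC)cc(CCC)cc2OC)C1=O | intermediate
8 | (4-bromobutoxy)(tert-butyl)dimethylsilane | CC(C)(C)[Si](C)(C)OCCCCBr | starting material
9 | [4-(tert-butyldimethylsilyloxy)butyl]triphenylphosphonium bromide | CC(C)(C)[Si](C)(C)OCCCC[P+](c1ccccc1)(c1ccccc1)c1ccccc1.[Br-] | intermediate
10 | [4-(tert-butyldimethylsilyloxy)butylidene]triphenylphosphorane (formed in the flask, not isolated) | CC(C)(C)[Si](C)(C)OCCCC=P(c1ccccc1)(c1ccccc1)c1ccccc1 | intermediate
11 | 4-(tert-butyldimethylsilyloxy)-3-(2,6-dimethoxy-4-propylphenoxy)-5-methoxypyrylium trifluoromethanesulfonate (formed in the flask, not isolated) | COc1c[o+]cc(Oc2c(OC)cc(CCC)cc2OC)c1O[Si](C)(C)C(C)(C)C.[O-]S(=O)(=O)C(F)(F)F | intermediate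
12 | {4-(tert-butyldimethylsilyloxy)-1-[4-(tert-butyldimethylsilyloxy)-3-(2,6-dimethoxy-4-propylphenoxy)-5-methoxy-2H-pyran-2-yl]butyl}triphenylphosphonium trifluoromethanesulfonate (mixture of racemic diastereomers; formed in the flask, not isolated) | COC1=COC(C(CCCO[Si](C)(C)C(C)(C)C)[P+](c2ccccc2)(c2ccccc2)c2ccccc2)C(Oc2c(OC)cc(CCC)cc2OC)=C1O[Si](C)(C)C(C)(C)C.[O-]S(=O)(=O)C(F)(F)F | intermediate
13 | [1,7-bis(tert-butyldimethylsilyloxy)-6-(2,6-dimethoxy-4-propylphenoxy)-8-methoxy-9-oxonona-5,7-dien-4-yl]triphenylphosphonium trifluoromethanesulfonate (alkene geometry not assigned; formed in the flask, not isolated) | O=CC(OC)=C(O[Si](C)(C)C(C)(C)C)C(Oc1c(OC)cc(CCC)cc1OC)=CC(CCCO[Si](C)(C)C(C)(C)C)[P+](c1ccccc1)(c1ccccc1)c1ccccc1.[O-]S(=O)(=O)C(F)(F)F | intermediate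
14 | tert-butyl{3-[4-(tert-butyldimethylsilyloxy)-3-(2,6-dimethoxy-4-propylphenoxy)-5-methoxyphenyl]propoxy}dimethylsilane | CCCc1cc(OC)c(Oc2cc(CCCO[Si](C)(C)C(C)(C)C)cc(OC)c2O[Si](C)(C)C(C)(C)C)c(OC)c1 | intermediate
15 | 2-(2,6-dimethoxy-4-propylphenoxy)-4-(3-hydroxypropyl)-6-methoxyphenol | CCCc1cc(OC)c(Oc2cc(CCCO)cc(OC)c2O)c(OC)c1 | target

## Step count and risks

Total step count: 6. Longest linear sequence: 5 steps (steps 1, 2, 3, 5, 6).

**Step 5.** The phosphorane may attack silicon (returning 7) or C4 instead of an α-carbon. It may also be used up as a base by proton transfer from 12, or olefinate the aldehyde of 13 intermolecularly before ring closure.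

The fallback uses known chemistry, sets out from 1 and comes back to the route at 15. 5-Bromovanillin is benzylated (BnBr, K2CO3, DMF) to 4-(benzyloxy)-3-bromo-5-methoxybenzaldehyde F1. Ullmann diaryl ether coupling of 1 with F1 (CuI, picolinic acid, K3PO4, DMSO, 100 °C) should give 4-(benzyloxy)-3-(2,6-dimethoxy-4-propylphenoxy)-5-methoxybenzaldehyde F2. Wittig olefination with Ph3P=CHCO2Et (toluene, 80 °C) should give ethyl (E)-3-[4-(benzyloxy)-3-(2,6-dimethoxy-4-propylphenoxy)-5-methoxyphenyl]prop-2-enoate F3. Hydrogenation (H2, Pd/C, EtOAc–EtOH) saturates the alkene and removes the benzyl group to give ethyl 3-[3-(2,6-dimethoxy-4-propylphenoxy)-4-hydroxy-5-methoxyphenyl]propanoate F4. Reduction with LiAlH4 (THF, 0 °C) leads to 15.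

**Step 3.** The condensation may stall after the first aminomethylenation, because the vinylogous amide deactivates the remaining α-methylene group.

The fallback sets out from 4 and comes back at 7. One equivalent of 5 at 70 °C should give the mono-enaminone 4-(dimethylamino)-3-(2,6-dimethoxy-4-propylphenoxy)-1-methoxybut-3-en-2-one F5. Which methylene group reacts first is without consequence, since both regioisomers lead to 7. Deprotonation of the remaining α'-methylene group with LiN(SiMe3)2 (THF, −78 °C) and Claisen formylation with ethyl formate should give 5-(dimethylamino)-4-(2,6-dimethoxy-4-propylphenoxy)-1-hydroxy-2-methoxypenta-1,4-dien-3-one F6. On work-up with aq HCl, F6 should close to 7 with loss of dimethylamine.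

**Step 1.** The hindered phenoxide may open the epoxide slowly, so that the product alkoxide adds to further epoxide and oligomers form.

The fallback sets out from 1 and comes back at 3. Alkylation of 1 with excess epichlorohydrin (K2CO3, MeCN, reflux) should give 2-[(2,6-dimethoxy-4-propylphenoxy)methyl]oxirane F7. Its epoxide is then opened at the terminal carbon by methanol (NaOMe catalytic, MeOH, reflux) to give 3.

## Further compounds

F1 | step 5 | 4-(benzyloxy)-3-bromo-5-methoxybenzaldehyde | COc1cc(C=O)cc(Br)c1OCc1ccccc1
F2 | step 5 | 4-(benzyloxy)-3-(2,6-dimethoxy-4-propylphenoxy)-5-methoxybenzaldehyde | CCCc1cc(OC)c(Oc2cc(C=O)cc(OC)c2OCc2ccccc2)c(OC)c1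
F3 | step 5 | ethyl (E)-3-[4-(benzyloxy)-3-(2,6-dimethoxy-4-propylphenoxy)-5-methoxyphenyl]prop-2-enoate | CCCc1cc(OC)c(Oc2cc(/C=C/C(=O)OCC)cc(OC)c2OCc2ccccc2)c(OC)c1
F4 | step 5 | ethyl 3-[3-(2,6-dimethoxy-4-propylphenoxy)-4-hydroxy-5-methoxyphenyl]propanoate | CCCc1cc(OC)c(Oc2cc(CCC(=O)OCC)cc(OC)c2O)c(OC)c1
F5 | step 3 | 4-(dimethylamino)-3-(2,6-dimethoxy-4-propylphenoxy)-1-methoxybut-3-en-2-one | COCC(=O)C(=CN(C)C)Oc1c(OC)cc(CCC)cc1OC
F6 | step 3 | 5-(dimethylamino)-4-(2,6-dimethoxy-4-propylphenoxy)-1-hydroxy-2-methoxypenta-1,4-dien-3-one | OC=C(OC)C(=O)C(=CN(C)C)Oc1c(OC)cc(CCC)cc1OC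
F7 | step 1 | 2-[(2,6-dimethoxy-4-propylphenoxy)methyl]oxirane | CCCc1cc(OC)c(OCC2CO2)c(OC)c1
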